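The oxolane ring is read as a cycloadduct: C2–O1–C5 with its two aryl groups is a carbonyl ylide, and C3–C4 with the two hydroxymethyl carbons is a fumaric acid unit; the twofold axis makes both junctions alike. Sensitised C–C cleavage of a trans-2,3-diaryloxirane (from syringaldehyde by reductive dimerisation and epoxidation) gives the ylide, which adds to a C2-symmetric fumaroyl bis-sultam. This one [3+2] step forms C2–C3 and C4–C5, closes the ring and sets C3/C4 (trans, absolute configuration). Phenol-assisted equilibration of the benzylic centres C2/C5 then gives the all-trans ring, and hydride cleavage of the auxiliaries releases the two hydroxymethyl groups.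

Key step: step 5

Assumption: N-enoyl derivatives of (2R)-bornane-10,2-sultam are taken to be attacked by 1,3-dipoles on the Cα-re face (s-cis conformer, C=O anti to SO2), the sense reported for their other dipolar cycloadditions; the sense of induction is to be confirmed on 12, and the (2S)-sultam would serve if it proved opposite.

Step 1
Reactants: 1 syringaldehyde
Product: 2 4-(benzyloxy)-3,5-dimethoxybenzaldehyde
Conditions: BnBr, K2CO3, DMF, 60 °C
Reagents that add atoms: benzyl bromide, BrCc1ccccc1
Why: Williamson ether synthesis (SN2 O-alkylation of the acidic para-formyl phenoxide) should protect the phenol as an ether that survives low-valent titanium, the dioxirane and the sensitised irradiation.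

Step 2
Reactants: 2 4-(benzyloxy)-3,5-dimethoxybenzaldehyde (two molecules)
Product: 3 (E)-1,2-bis(4-benzyloxy-3,5-dimethoxyphenyl)ethene
Conditions: TiCl4, Zn, pyridine, THF, reflux
Reagents that add atoms: none
Why: McMurry reductive homocoupling of an aromatic aldehyde (titanium pinacolate, then deoxygenation) should give the thermodynamically preferred E-stilbene, the aryl ethers being inert.

Step 3
Reactants: 3 (E)-1,2-bis(4-benzyloxy-3,5-dimethoxyphenyl)ethene
Product: 4 trans-2,3-bis(4-benzyloxy-3,5-dimethoxyphenyl)oxirane (racemic)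
Conditions: dimethyldioxirane (acetone solution), CH2Cl2, 0 °C
Reagents that add atoms: dimethyldioxirane, CC1(C)OO1
Why: Concerted, stereospecific syn oxygen transfer from the dioxirane to the electron-rich E-alkene should give the trans-epoxide under neutral conditions that avoid acid-induced Meinwald rearrangement; the racemate suffices because both epoxide stereocentres are erased in step 5.

Step 4
Reactants: 5 (2R)-bornane-10,2-sultam (two molecules); 6 fumaryl chloride
Product: 8 N,N'-fumaroylbis[(2R)-bornane-10,2-sultam], via sodium sultamide 7 (not isolated)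
Conditions: NaH (1.05 equiv per 5), toluene, 0 °C to rt; then 6 (0.5 equiv per 5), 0 °C to rt
Reagents that add atoms: none
Why: N-Acylation of two equivalents of the sodium sultamide by the two acid chloride termini of 6 (nucleophilic acyl substitution, the standard preparation of N-enoyl sultams) should give the crystalline C2-symmetric dipolarophile with the E geometry retained.

Step 5
Reactants: 4 trans-2,3-bis(4-benzyloxy-3,5-dimethoxyphenyl)oxirane (1.5 equiv); 8 N,N'-fumaroylbis[(2R)-bornane-10,2-sultam]
Product: 10 N,N'-[(2R,3S,4S,5S)-2,5-bis(4-benzyloxy-3,5-dimethoxyphenyl)oxolane-3,4-dicarbonyl]bis[(2R)-bornane-10,2-sultam] (2,5-cis), via carbonyl ylide 9 (not isolated)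
Conditions: 9,10-dicyanoanthracene (5 mol%), MeCN/CH2Cl2 (degassed), 420 nm LEDs, Ar, 20 °C
Reagents that add atoms: none
Why: Excited 9,10-dicyanoanthracene should oxidise the trialkoxyaryl epoxide to its radical cation, whose oxirane C–C bond breaks, and back electron transfer then gives the planar W-shaped (exo,exo) carbonyl ylide 9, which adds to 8 in a suprafacial 1,3-dipolar [3+2] cycloaddition (HOMO of the ylide, LUMO of the fumaramide) that forms C2–C3 and C4–C5 together. The closest known reaction type is the electron-transfer-sensitised carbonyl ylide cycloaddition of 2,3-diaryloxiranes with fumarates and other electron-poor alkenes, joined to the auxiliary-controlled cycloadditions of N-enoyl bornane-10,2-sultams with nitrile oxides and azomethine ylides. The oxolane ring is closed by the intermolecular cycloaddition itself, both σ-bonds being made on one face of each partner in a five-membered transition state. C3 and C4 should be trans because the E geometry of the alkene is transferred stereospecifically, and their absolute configuration (3S,4S) should follow from attack on the Cα-re/Cα'-re face that both sultam units leave open; C2 and C5 should be cis because the W-ylide adds suprafacially, which leaves C2 cis and C5 trans to the neighbouring acyl group. The only selectivity that must be secured here is the π-face of the dipolarophile, and the matched double auxiliary is there to secure it. C2/C5 epimers from the minor exo,endo ylide are carried on because step 6 converges them, and a high concentration of the electron-poor alkene should let trapping outrun re-closure of the ylide.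

Step 6
Reactants: 10 the 2,5-cis dibenzyl bis-sultam cycloadduct
Product: 12 N,N'-[(2S,3S,4S,5S)-2,5-bis(4-hydroxy-3,5-dimethoxyphenyl)oxolane-3,4-dicarbonyl]bis[(2R)-bornane-10,2-sultam] (all-trans), via 2,5-cis bisphenol 11 (not isolated)
Conditions: H2 (1 atm), Pd/C, EtOAc/THF, rt; filter, concentrate; then CF3CO2H (0.2 equiv), CH2Cl2, 0 °C to rt
Reagents that add atoms: none
Why: Hydrogenolysis of the two aryl benzyl ethers under neutral conditions, then acid-catalysed reversible opening of the benzylic C2–O and C5–O bonds through the para-hydroxybenzyl cation (protonated para-quinone methide) and 5-membered re-closure by the retained hydroxyl, should place each aryl trans to its neighbouring acyl group under thermodynamic control (known acid-mediated C2 epimerisation of 2,5-diaryltetrahydrofuran lignans); C3/C4 are not enolised, so they dictate 2S,5S, no free hydroxymethyl group is yet present to divert the cation to a furofuran, and crystallisation of 12 should remove any diastereomer from attack on the other alkene face.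

Step 7
Reactants: 12 the all-trans bisphenol bis-sultam
Product: 13 huazhongilexin, (2S,3R,4R,5S)-2,5-bis(4-hydroxy-3,5-dimethoxyphenyl)-3,4-bis(hydroxymethyl)oxolane
Conditions: LiAlH4 (excess), THF, 0 °C to rt; aqueous Rochelle salt/NH4Cl work-up
Reagents that add atoms: none
Why: Reductive cleavage of N-acyl sultams by LiAlH4 should give the two primary alcohols and release the auxiliary without touching a stereocentre (the descriptors at C3/C4 change from S to R only through substituent priority), the excess hydride covering the two phenols and the buffered work-up avoiding acid.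

Compound list
1 | syringaldehyde (4-hydroxy-3,5-dimethoxybenzaldehyde) | COc1cc(C=O)cc(OC)c1O | starting material
2 | 4-(benzyloxy)-3,5-dimethoxybenzaldehyde | COc1cc(C=O)cc(OC)c1OCc1ccccc1 | intermediate
3 | (E)-1,2-bis(4-benzyloxy-3,5-dimethoxyphenyl)ethene | COc1cc(/C=C/c2cc(OC)c(OCc3ccccc3)c(OC)c2)cc(OC)c1OCc1ccccc1 | intermediate
4 | trans-2,3-bis(4-benzyloxy-3,5-dimethoxyphenyl)oxirane, racemic (2S,3S enantiomer drawn) | COc1cc([C@@H]2O[C@H]2c2cc(OC)c(OCc3ccccc3)c(OC)c2)cc(OC)c1OCc1ccccc1 | intermediate
5 | (2R)-bornane-10,2-sultam [(1S,2R)-2,10-camphorsultam] | CC1(C)[C@@H]2CC[C@]13CS(=O)(=O)N[C@@H]3C2 | starting material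
6 | fumaryl chloride [(E)-but-2-enedioyl dichloride] | O=C(Cl)/C=C/C(Cl)=O | starting material
7 | sodium salt of 5 (N-sodio sultamide) | CC1(C)[C@@H]2CC[C@]13CS(=O)(=O)[N-][C@@H]3C2.[Na+] | intermediate (not isolated)
8 | N,N'-fumaroylbis[(2R)-bornane-10,2-sultam] | O=C(/C=C/C(=O)N1[C@@H]2C[C@H]3CC[C@]2(CS1(=O)=O)C3(C)C)N1[C@@H]2C[C@H]3CC[C@]2(CS1(=O)=O)C3(C)C | intermediate
9 | exo,exo (W-shaped) carbonyl ylide, 1,3-bis(4-benzyloxy-3,5-dimethoxyphenyl)-2-oxa-allyl zwitterion | COc1cc([CH-]/[O+]=C/c2cc(OC)c(OCc3ccccc3)c(OC)c2)cc(OC)c1OCc1ccccc1 | intermediate (not isolated)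
10 | N,N'-[(2R,3S,4S,5S)-2,5-bis(4-benzyloxy-3,5-dimethoxyphenyl)oxolane-3,4-dicarbonyl]bis[(2R)-bornane-10,2-sultam] (2,5-cis; 2,3-cis; 3,4-trans; 4,5-trans) | COc1cc([C@H]2O[C@@H](c3cc(OC)c(OCc4ccccc4)c(OC)c3)[C@@H](C(=O)N3[C@@H]4C[C@H]5CC[C@]4(CS3(=O)=O)C5(C)C)[C@@H]2C(=O)N2[C@@H]3C[C@H]4CC[C@]3(CS2(=O)=O)C4(C)C)cc(OC)c1OCc1ccccc1 | intermediate
11 | N,N'-[(2R,3S,4S,5S)-2,5-bis(4-hydroxy-3,5-dimethoxyphenyl)oxolane-3,4-dicarbonyl]bis[(2R)-bornane-10,2-sultam] (2,5-cis bisphenol) | COc1cc([C@H]2O[C@@H](c3cc(OC)c(O)c(OC)c3)[C@@H](C(=O)N3[C@@H]4C[C@H]5CC[C@]4(CS3(=O)=O)C5(C)C)[C@@H]2C(=O)N2[C@@H]3C[C@H]4CC[C@]3(CS2(=O)=O)C4(C)C)cc(OC)c1O | intermediate (not isolated)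
12 | N,N'-[(2S,3S,4S,5S)-2,5-bis(4-hydroxy-3,5-dimethoxyphenyl)oxolane-3,4-dicarbonyl]bis[(2R)-bornane-10,2-sultam] (all-trans bisphenol) | COc1cc([C@H]2O[C@H](c3cc(OC)c(O)c(OC)c3)[C@@H](C(=O)N3[C@@H]4C[C@H]5CC[C@]4(CS3(=O)=O)C5(C)C)[C@@H]2C(=O)N2[C@@H]3C[C@H]4CC[C@]3(CS2(=O)=O)C4(C)C)cc(OC)c1O | intermediate
13 | huazhongilexin, (2S,3R,4R,5S)-2,5-bis(4-hydroxy-3,5-dimethoxyphenyl)-3,4-bis(hydroxymethyl)oxolane | COc1cc([C@H]2O[C@H](c3cc(OC)c(O)c(OC)c3)[C@@H](CO)[C@@H]2CO)cc(OC)c1O | target

Total step count: 7. Longest linear sequence: 6 steps (steps 1, 2, 3, 5, 6, 7); step 4 is a one-step side branch.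

Steps most likely to fail

Step 5. The ylide may not discriminate well enough between the two faces of the fumaramide, or the hindered dipolarophile may trap it so slowly that it re-closes to the epoxide or is consumed by back reactions. The fallback replaces auxiliary control by resolution. It sets out from 4 and returns at 13. Epoxide 4 and commercial dimethyl fumarate, under the same sensitised irradiation, should give racemic dimethyl (2R*,3S*,4S*,5S*)-2,5-bis(4-benzyloxy-3,5-dimethoxyphenyl)oxolane-3,4-dicarboxylate F1. Hydrogenolysis (H2, Pd/C) should give the racemic 2,5-cis bisphenol diester F2, and catalytic CF3CO2H should equilibrate it to the racemic all-trans bisphenol diester F3. LiAlH4 then gives racemic 13, that is 13 together with its enantiomer F4. Preparative chromatography on a chiral stationary phase (amylose tris(3,5-dimethylphenylcarbamate)) separates 13 from F4.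

Step 6. During the acid equilibration the benzylic cation may be captured irreversibly by the neighbouring electron-rich ring (Friedel–Crafts closure to an aryltetralin) instead of re-closing the oxolane, or the equilibration may stay incomplete. The fallback avoids cations altogether. It sets out from 10 and returns at 12. The benzyl-protected adduct 10 is epimerised by a thiol-catalysed radical chain (polarity-reversal catalysis: iPr3SiSH cat., di-tert-butyl hyponitrite cat., benzene, 60 °C). Reversible hydrogen-atom abstraction at the electron-rich benzylic C2–H and C5–H, with the α-carbonyl C3–H and C4–H left alone, should lead to the all-trans dibenzyl bis-sultam F5. Hydrogenolysis (H2, Pd/C, EtOAc) of F5 then gives 12.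

Step 7. Hydride cleavage of the two hindered imides may be incomplete or unselective in the presence of aluminium phenoxides, and the basic medium may cause epimerisation or β-elimination at the aldehyde stage. The fallback separates removal of the auxiliary from the reduction. It sets out from 12 and returns at 13. Transesterification of 12 with Ti(OEt)4 in EtOH at reflux, which is not basic, should give diethyl (2S,3S,4S,5S)-2,5-bis(4-hydroxy-3,5-dimethoxyphenyl)oxolane-3,4-dicarboxylate F6 and the free sultam. The unhindered diester F6 is then reduced with LiBH4 in THF to 13.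

Further compounds
F1 | step 5 | racemic dimethyl (2R*,3S*,4S*,5S*)-2,5-bis(4-benzyloxy-3,5-dimethoxyphenyl)oxolane-3,4-dicarboxylate (2,5-cis; one enantiomer drawn) | COc1cc([C@H]2O[C@@H](c3cc(OC)c(OCc4ccccc4)c(OC)c3)[C@@H](C(=O)OC)[C@@H]2C(=O)OC)cc(OC)c1OCc1ccccc1
F2 | step 5 | racemic dimethyl (2R*,3S*,4S*,5S*)-2,5-bis(4-hydroxy-3,5-dimethoxyphenyl)oxolane-3,4-dicarboxylate (2,5-cis; one enantiomer drawn) | COc1cc([C@H]2O[C@@H](c3cc(OC)c(O)c(OC)c3)[C@@H](C(=O)OC)[C@@H]2C(=O)OC)cc(OC)c1O
F3 | step 5 | racemic dimethyl (2S*,3S*,4S*,5S*)-2,5-bis(4-hydroxy-3,5-dimethoxyphenyl)oxolane-3,4-dicarboxylate (all-trans; one enantiomer drawn) | COc1cc([C@H]2O[C@H](c3cc(OC)c(O)c(OC)c3)[C@@H](C(=O)OC)[C@@H]2C(=O)OC)cc(OC)c1O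
F4 | step 5 | (2R,3S,4S,5R)-2,5-bis(4-hydroxy-3,5-dimethoxyphenyl)-3,4-bis(hydroxymethyl)oxolane (enantiomer of 13) | COc1cc([C@@H]2O[C@@H](c3cc(OC)c(O)c(OC)c3)[C@H](CO)[C@H]2CO)cc(OC)c1O
F5 | step 6 | N,N'-[(2S,3S,4S,5S)-2,5-bis(4-benzyloxy-3,5-dimethoxyphenyl)oxolane-3,4-dicarbonyl]bis[(2R)-bornane-10,2-sultam] (all-trans) | COc1cc([C@H]2O[C@H](c3cc(OC)c(OCc4ccccc4)c(OC)c3)[C@@H](C(=O)N3[C@@H]4C[C@H]5CC[C@]4(CS3(=O)=O)C5(C)C)[C@@H]2C(=O)N2[C@@H]3C[C@H]4CC[C@]3(CS2(=O)=O)C4(C)C)cc(OC)c1OCc1ccccc1
F6 | step 7 | diethyl (2S,3S,4S,5S)-2,5-bis(4-hydroxy-3,5-dimethoxyphenyl)oxolane-3,4-dicarboxylate | COc1cc([C@H]2O[C@H](c3cc(OC)c(O)c(OC)c3)[C@@H](C(=O)OCC)[C@@H]2C(=O)OCC)cc(OC)c1O
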